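The cyclohexane ring (C5–C10) is closed last, at C8–C9. C8 is both the oxygen-bearing γ-carbon of the C12 lactone ring and the neighbour of the C9 carbinol, so this bond is a vinylogous aldol linkage. A 4-substituted butenolide whose side chain already holds C5, C6 and C10 and ends in a non-enolisable C9 aldehyde is converted into its 2-silyloxyfuran. Attack of furan C8 on the activated aldehyde forms the carbocycle, both new stereocentres (C8, C9) and the 7(11)-butenolide in one operation. C5/C10 come from an enantioselective Ireland–Claisen rearrangement and C6 from a Felkin-controlled ketone reduction; C7, the exo-methylene, the angelate and the enal follow.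

Key step: step 13

Assumption: the (R,R)-configured bromoborane is taken to give the (2S,3S) acid 8; if the sense of induction is the opposite, the (S,S) reagent is used and nothing else changes.

Numbering remark: ring compounds carry elemane numbers (vinyl C1=C2 and methyl C14 on C10; C3=C4(–C15) on C5; ring C5 to C10; lactone C11, C12 (carbonyl), C13). α is the face of O-8 and O-9, β that of C14. TBS = tert-butyldimethylsilyl, TMS = trimethylsilyl.

Step 1
Reactants: 1 3-methylbut-2-en-1-ol (prenol); 2 3-methylbut-2-enoic acid (senecioic acid)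
Product: 3 prenyl senecioate (3-methylbut-2-en-1-yl 3-methylbut-2-enoate)
Conditions: DCC, DMAP (cat.), CH2Cl2, 0 °C to rt
Reagents that add atoms: none
Why: Steglich esterification of an unhindered primary allylic alcohol; no stereocentre is involved.

Step 2
Reactants: 3 prenyl senecioate
Product: 4 (E)-4-hydroxy-3-methylbut-2-en-1-yl 3-methylbut-2-enoate
Conditions: SeO2 (0.3 equiv), t-BuOOH (2.5 equiv), salicylic acid (0.1 equiv), CH2Cl2, 0 °C to rt, stopped at the alcohol stage
Reagents that add atoms: selenium dioxide, O=[Se]=O (delivers the oxygen and is regenerated by tert-butyl hydroperoxide, CC(C)(C)OO)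
Why: Catalytic selenium dioxide allylic oxidation (ene reaction, then [2,3] shift) should take the electron-rich prenyl alkene rather than the conjugated senecioate and oxidise the methyl trans to the CH2O chain, giving the E-alcohol.

Step 3
Reactants: 4 (E)-4-hydroxy-3-methylbut-2-en-1-yl 3-methylbut-2-enoate
Product: 5 (E)-4-(tert-butyldimethylsilyloxy)-3-methylbut-2-en-1-yl 3-methylbut-2-enoate
Conditions: TBSCl, imidazole, CH2Cl2, rt
Reagents that add atoms: tert-butyldimethylsilyl chloride, CC(C)(C)[Si](C)(C)Cl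
Why: Standard silylation of a primary alcohol; a silyl ether is chosen for the future C9 oxygen because it tolerates the boron Lewis acid of step 4.

Step 4
Reactants: 5 (E)-4-(tert-butyldimethylsilyloxy)-3-methylbut-2-en-1-yl 3-methylbut-2-enoate
Product: 8 (2S,3S)-3-[(tert-butyldimethylsilyloxy)methyl]-3-methyl-2-(prop-1-en-2-yl)pent-4-enoic acid, via boron dienolate 6 (not isolated), via acyloxyborane 7 (not isolated)
Conditions: (R,R)-2-bromo-4,5-diphenyl-1,3-bis[3,5-bis(trifluoromethyl)phenylsulfonyl]-1,3,2-diazaborolidine (1.3 equiv), Et3N (3 equiv), toluene–hexane, −78 °C, then 4 °C; aqueous work-up at pH 3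
Reagents that add atoms: none
Why: Boron-mediated enantioselective Ireland–Claisen rearrangement: the boron-complexed senecioate is s-trans, so γ-deprotonation by Et3N should give the dienolate with isopropenyl trans to O–B, and its [3,3] shift through a chair with the E-alkene (CH2OTBS equatorial, methyl axial) sets C5 and C10 in the required relative sense, while the C2-symmetric sulfonamide controller selects the enantiotopic face.

Step 5
Reactants: 8 (2S,3S)-3-[(tert-butyldimethylsilyloxy)methyl]-3-methyl-2-(prop-1-en-2-yl)pent-4-enoic acid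
Product: 9 (2S,3S)-3-[(tert-butyldimethylsilyloxy)methyl]-3-methyl-2-(prop-1-en-2-yl)pent-4-en-1-ol
Conditions: LiAlH4, THF, 0 °C to rt; Rochelle salt work-up
Reagents that add atoms: none
Why: Hydride reduction of the carboxylic acid proceeds through the carboxylate, so the allylic C5 centre is not epimerised; the silyl ether and the isolated alkenes are inert.

Step 6
Reactants: 9 (2S,3S)-3-[(tert-butyldimethylsilyloxy)methyl]-3-methyl-2-(prop-1-en-2-yl)pent-4-en-1-ol
Product: 10 (2S,3S)-3-[(tert-butyldimethylsilyloxy)methyl]-3-methyl-2-(prop-1-en-2-yl)pent-4-enal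
Conditions: Dess–Martin periodinane, pyridine, CH2Cl2, 0 °C; used at once
Reagents that add atoms: none
Why: Buffered Dess–Martin oxidation is mild enough to keep the β,γ-unsaturated aldehyde from epimerising at C5 or moving into conjugation.

Step 7
Reactants: 10 (2S,3S)-3-[(tert-butyldimethylsilyloxy)methyl]-3-methyl-2-(prop-1-en-2-yl)pent-4-enal; 11 4-bromofuran-2(5H)-one
Product: 12 4-[(2S,3S)-3-[(tert-butyldimethylsilyloxy)methyl]-1-hydroxy-3-methyl-2-(prop-1-en-2-yl)pent-4-en-1-yl]furan-2(5H)-one (both C6 epimers)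
Conditions: CrCl2 (4 equiv), NiCl2 (2 mol %), DMF, rt
Reagents that add atoms: none
Why: Nozaki–Hiyama–Kishi coupling: nickel-catalysed insertion into the activated vinylic C–Br bond and transfer to trivalent chromium should give an alkenylchromium that adds to the hindered aldehyde without enolising it; Felkin addition is expected to favour the unwanted C6 epimer, which does not matter because C6 is reset in steps 8 and 9.

Step 8
Reactants: 12 4-[(2S,3S)-3-[(tert-butyldimethylsilyloxy)methyl]-1-hydroxy-3-methyl-2-(prop-1-en-2-yl)pent-4-en-1-yl]furan-2(5H)-one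
Product: 13 4-[(2S,3S)-3-[(tert-butyldimethylsilyloxy)methyl]-3-methyl-2-(prop-1-en-2-yl)pent-4-enoyl]furan-2(5H)-one
Conditions: Dess–Martin periodinane, pyridine, CH2Cl2, 0 °C to rt
Reagents that add atoms: none
Why: Dess–Martin oxidation of the allylic carbinol converges both C6 epimers on one ketone under conditions too mild to enolise C5.

Step 9
Reactants: 13 4-[(2S,3S)-3-[(tert-butyldimethylsilyloxy)methyl]-3-methyl-2-(prop-1-en-2-yl)pent-4-enoyl]furan-2(5H)-one
Product: 14 4-[(1S,2S,3S)-3-[(tert-butyldimethylsilyloxy)methyl]-1-hydroxy-3-methyl-2-(prop-1-en-2-yl)pent-4-en-1-yl]furan-2(5H)-one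
Conditions: NaBH4, CeCl3·7H2O, MeOH, −78 °C
Reagents that add atoms: none
Why: Luche 1,2-reduction: with the quaternary C10 group anti to the incoming hydride and H-5 rather than isopropenyl next to the butenolide, Felkin–Anh attack should give the 6S alcohol (6β in the later ring), while CeCl3 suppresses conjugate reduction of the ene-dicarbonyl system.

Step 10
Reactants: 14 4-[(1S,2S,3S)-3-[(tert-butyldimethylsilyloxy)methyl]-1-hydroxy-3-methyl-2-(prop-1-en-2-yl)pent-4-en-1-yl]furan-2(5H)-one
Product: 15 4-[(1S,2S,3S)-1-(tert-butyldimethylsilyloxy)-3-[(tert-butyldimethylsilyloxy)methyl]-3-methyl-2-(prop-1-en-2-yl)pent-4-en-1-yl]furan-2(5H)-one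
Conditions: TBSOTf, 2,6-lutidine, CH2Cl2, 0 °C
Reagents that add atoms: tert-butyldimethylsilyl triflate, CC(C)(C)[Si](C)(C)OS(=O)(=O)C(F)(F)F
Why: The silyl triflate silylates the hindered secondary alcohol, and 2,6-lutidine is too weak and hindered a base to enolise the butenolide.

Step 11
Reactants: 15 4-[(1S,2S,3S)-1-(tert-butyldimethylsilyloxy)-3-[(tert-butyldimethylsilyloxy)methyl]-3-methyl-2-(prop-1-en-2-yl)pent-4-en-1-yl]furan-2(5H)-one
Product: 16 4-[(1S,2S,3S)-1-(tert-butyldimethylsilyloxy)-3-(hydroxymethyl)-3-methyl-2-(prop-1-en-2-yl)pent-4-en-1-yl]furan-2(5H)-one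
Conditions: HF·pyridine, pyridine, THF, 0 °C, followed closely
Reagents that add atoms: none
Why: Selective fluoride cleavage of silyl ethers: the primary C9 ether is far more accessible than the secondary C6 ether, which is flanked by the branched C5 and the butenolide.

Step 12
Reactants: 16 4-[(1S,2S,3S)-1-(tert-butyldimethylsilyloxy)-3-(hydroxymethyl)-3-methyl-2-(prop-1-en-2-yl)pent-4-en-1-yl]furan-2(5H)-one
Product: 17 (2S,3S,4S)-4-(tert-butyldimethylsilyloxy)-2-ethenyl-2-methyl-4-(5-oxo-2,5-dihydrofuran-3-yl)-3-(prop-1-en-2-yl)butanal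
Conditions: Dess–Martin periodinane, pyridine, CH2Cl2, rt
Reagents that add atoms: none
Why: Dess–Martin oxidation of the neopentyl alcohol gives an aldehyde on a quaternary carbon, which cannot enolise or epimerise.

Step 13
Reactants: 17 (2S,3S,4S)-4-(tert-butyldimethylsilyloxy)-2-ethenyl-2-methyl-4-(5-oxo-2,5-dihydrofuran-3-yl)-3-(prop-1-en-2-yl)butanal
Product: 20 6β-(tert-butyldimethylsilyloxy)-9α-hydroxy-13-norelema-1,3,7(11)-trien-12,8α-olide, via silyloxyfuran 18 (not isolated), via 9-O-trimethylsilyl ether 19 (not isolated)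
Conditions: TMSOTf (1.5 equiv), Et3N (1.05 equiv), CH2Cl2 (0.005 M), −78 to −20 °C; then 1 M HCl, THF, 0 °C
Reagents that add atoms: none
Why: Et3N and TMSOTf convert the butenolide by γ-deprotonation at C8 into the aromatic 2-trimethylsilyloxyfuran 18 (the amine is then spent, so the product is not re-enolised), the surplus TMSOTf activates the non-enolisable C9 aldehyde, furan C8 (its most nucleophilic position) attacks it, silyl transfer to the new alkoxide restores the butenolide as 19, and the acidic work-up frees O-9. The closest known reaction type is the vinylogous Mukaiyama aldol reaction of 2-silyloxyfurans with aldehydes, here run intramolecularly. The cyclohexane closes in a 6-exo-trig mode (6-enolendo with respect to the furan), whereas attack through C11 would need a seven-membered ring. C8 is set by the furan face that the tether reaches: in the intended chair H-6 lies in the furan plane beside H-11, the silyloxy group is axial and out of that plane, and isopropenyl and vinyl are equatorial, which puts O-8 equatorial and H-8 on the β-face. C9 is set by the activated aldehyde oxygen taking the axial site, anti to the axial C14 methyl, gauche only to vinyl and facing a single syn-axial hydrogen (H-5), which gives the 9α-oxygen. The step needs the correct topicity at C8 and C9 relative to C5, C6 and C10; this rests on the chair preference just described, which must outweigh one syn-axial methyl/oxygen contact, and on high dilution against intermolecular aldol reaction.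

Step 14
Reactants: 20 6β-(tert-butyldimethylsilyloxy)-9α-hydroxy-13-norelema-1,3,7(11)-trien-12,8α-olide
Product: 21 6β-(tert-butyldimethylsilyloxy)-9α-hydroxy-13-norelema-1,3-dien-12,8α-olide (7αH, trans-fused lactone)
Conditions: Cu(OAc)2·H2O (5 mol %), 1,2-bis(diphenylphosphino)benzene (5 mol %), (EtO)2MeSiH (3 equiv), t-BuOH (3 equiv), toluene, rt; mild acidic work-up
Reagents that add atoms: none
Why: Copper hydride conjugate reduction is selective for the butenolide over the vinyl and isopropenyl groups, and hydride should reach C7 from the α-face because the β-face is screened by the axial 6-silyloxy group next to C7 and by the axial C14 methyl, whereas the α-face carries only the small axial 9-hydroxyl, so C11 ends equatorial and the lactone trans-fused.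

Step 15
Reactants: 21 6β-(tert-butyldimethylsilyloxy)-9α-hydroxy-13-norelema-1,3-dien-12,8α-olide
Product: 24 6β-(tert-butyldimethylsilyloxy)-9α-hydroxyelema-1,3,11(13)-trien-12,8α-olide, via Mannich base 22 (not isolated), via trimethylammonium iodide 23 (not isolated)
Conditions: LiN(SiMe3)2 (2.3 equiv), THF, −78 °C; Eschenmoser's salt, −78 to 0 °C; H2O quench; crude amine: MeI, MeOH, rt; then NaHCO3 (aq), CH2Cl2
Reagents that add atoms: N,N-dimethylmethyleneiminium iodide (Eschenmoser's salt), C=[N+](C)C.[I-]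
Why: Mannich methylenation of the lactone lithium enolate (O-9 carried as its alkoxide), N-methylation and base-induced loss of trimethylamine should give the exocyclic alkene; C7 is not touched and the transient C11 centre disappears.

Step 16
Reactants: 24 6β-(tert-butyldimethylsilyloxy)-9α-hydroxyelema-1,3,11(13)-trien-12,8α-olide; 25 angelic acid ((Z)-2-methylbut-2-enoic acid)
Product: 27 9α-angeloyloxy-6β-(tert-butyldimethylsilyloxy)elema-1,3,11(13)-trien-12,8α-olide, via mixed anhydride 26 (not isolated)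
Conditions: 25, 2,4,6-trichlorobenzoyl chloride, Et3N, toluene, rt; then 24, toluene, 80 °C (no DMAP)
Reagents that add atoms: none
Why: Yamaguchi-type acylation through the 2,4,6-trichlorobenzoic mixed anhydride without DMAP is the established way to transfer an angeloyl group without Z-to-E drift to the tiglate, and the alcohol attacks the less hindered angeloyl carbonyl.

Step 17
Reactants: 27 9α-angeloyloxy-6β-(tert-butyldimethylsilyloxy)elema-1,3,11(13)-trien-12,8α-olide
Product: 29 9α-angeloyloxy-6β-(tert-butyldimethylsilyloxy)-15-oxoelema-1,3,11(13)-trien-12,8α-olide, via allylic alcohol 28 (not isolated)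
Conditions: SeO2 (2.5 equiv), 1,4-dioxane, 80 °C
Reagents that add atoms: selenium dioxide, O=[Se]=O
Why: Selenium dioxide allylic oxidation (ene reaction, [2,3] shift, then oxidation of alcohol 28) should occur at the isopropenyl methyl, the only electron-rich alkene with accessible allylic hydrogens: the vinyl group has none, the acrylate-type alkenes of lactone and angelate are deactivated, and H-5 is shielded between C6 and the quaternary C10.

Step 18
Reactants: 29 9α-angeloyloxy-6β-(tert-butyldimethylsilyloxy)-15-oxoelema-1,3,11(13)-trien-12,8α-olide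
Product: 30 9α-angeloyloxy-6β-hydroxy-15-oxoelema-1,3,11(13)-trien-12,8α-olide (CNP0320538.1)
Conditions: HF (48 % aq), MeCN, 0 °C to rt
Reagents that add atoms: none
Why: Acidic fluoride desilylation removes the hindered secondary silyl ether without base, so the α-methylene lactone, the enal and the angelate are not exposed to nucleophiles.

Compound list

1 | 3-methylbut-2-en-1-ol (prenol) | CC(C)=CCO | starting material
2 | 3-methylbut-2-enoic acid (senecioic acid) | CC(C)=CC(=O)O | starting material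
3 | prenyl senecioate | CC(C)=CCOC(=O)C=C(C)C | intermediate
4 | (E)-4-hydroxy-3-methylbut-2-en-1-yl 3-methylbut-2-enoate | CC(C)=CC(=O)OC/C=C(\C)CO | intermediate
5 | (E)-4-(tert-butyldimethylsilyloxy)-3-methylbut-2-en-1-yl 3-methylbut-2-enoate | CC(C)=CC(=O)OC/C=C(\C)CO[Si](C)(C)C(C)(C)C | intermediate
6 | boron dienolate of 5 (O-boryl ketene acetal, isopropenyl trans to O–B, boron bound to the (R,R)-bis-sulfonamide) | CC(=C)/C=C(/OB1N(S(=O)(=O)c2cc(C(F)(F)F)cc(C(F)(F)F)c2)[C@H](c2ccccc2)[C@@H](c2ccccc2)N1S(=O)(=O)c1cc(C(F)(F)F)cc(C(F)(F)F)c1)\OC/C=C(\C)CO[Si](C)(C)C(C)(C)C | intermediate (not isolated)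
7 | acyloxyborane of acid 8 (boron carboxylate with the same ligand) | CC(C)(C)[Si](C)(C)OC[C@@](C)(C=C)[C@H](C(C)=C)C(=O)OB1N(S(=O)(=O)c2cc(C(F)(F)F)cc(C(F)(F)F)c2)[C@H](c2ccccc2)[C@@H](c2ccccc2)N1S(=O)(=O)c1cc(C(F)(F)F)cc(C(F)(F)F)c1 | intermediate (not isolated)
8 | (2S,3S)-3-[(tert-butyldimethylsilyloxy)methyl]-3-methyl-2-(prop-1-en-2-yl)pent-4-enoic acid | CC(C)(C)[Si](C)(C)OC[C@@](C)(C=C)[C@H](C(C)=C)C(=O)O | intermediate
9 | (2S,3S)-3-[(tert-butyldimethylsilyloxy)methyl]-3-methyl-2-(prop-1-en-2-yl)pent-4-en-1-ol | CC(C)(C)[Si](C)(C)OC[C@@](C)(C=C)[C@H](C(C)=C)CO | intermediate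
10 | (2S,3S)-3-[(tert-butyldimethylsilyloxy)methyl]-3-methyl-2-(prop-1-en-2-yl)pent-4-enal | CC(C)(C)[Si](C)(C)OC[C@@](C)(C=C)[C@H](C(C)=C)C=O | intermediate
11 | 4-bromofuran-2(5H)-one | O=C1C=C(Br)CO1 | starting material
12 | 4-[(2S,3S)-3-[(tert-butyldimethylsilyloxy)methyl]-1-hydroxy-3-methyl-2-(prop-1-en-2-yl)pent-4-en-1-yl]furan-2(5H)-one, both C6 epimers | CC(C)(C)[Si](C)(C)OC[C@@](C)(C=C)[C@H](C(C)=C)C(O)C1=CC(=O)OC1 | intermediate
13 | 4-[(2S,3S)-3-[(tert-butyldimethylsilyloxy)methyl]-3-methyl-2-(prop-1-en-2-yl)pent-4-enoyl]furan-2(5H)-one | CC(C)(C)[Si](C)(C)OC[C@@](C)(C=C)[C@H](C(C)=C)C(=O)C1=CC(=O)OC1 | intermediate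
14 | 4-[(1S,2S,3S)-3-[(tert-butyldimethylsilyloxy)methyl]-1-hydroxy-3-methyl-2-(prop-1-en-2-yl)pent-4-en-1-yl]furan-2(5H)-one | CC(C)(C)[Si](C)(C)OC[C@@](C)(C=C)[C@H](C(C)=C)[C@H](O)C1=CC(=O)OC1 | intermediate
15 | 4-[(1S,2S,3S)-1-(tert-butyldimethylsilyloxy)-3-[(tert-butyldimethylsilyloxy)methyl]-3-methyl-2-(prop-1-en-2-yl)pent-4-en-1-yl]furan-2(5H)-one | CC(C)(C)[Si](C)(C)OC[C@@](C)(C=C)[C@H](C(C)=C)[C@H](O[Si](C)(C)C(C)(C)C)C1=CC(=O)OC1 | intermediate
16 | 4-[(1S,2S,3S)-1-(tert-butyldimethylsilyloxy)-3-(hydroxymethyl)-3-methyl-2-(prop-1-en-2-yl)pent-4-en-1-yl]furan-2(5H)-one | OC[C@@](C)(C=C)[C@H](C(C)=C)[C@H](O[Si](C)(C)C(C)(C)C)C1=CC(=O)OC1 | intermediate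
17 | (2S,3S,4S)-4-(tert-butyldimethylsilyloxy)-2-ethenyl-2-methyl-4-(5-oxo-2,5-dihydrofuran-3-yl)-3-(prop-1-en-2-yl)butanal (precursor of the key step) | O=C[C@@](C)(C=C)[C@H](C(C)=C)[C@H](O[Si](C)(C)C(C)(C)C)C1=CC(=O)OC1 | intermediate
18 | (2S,3S,4S)-4-(tert-butyldimethylsilyloxy)-2-ethenyl-2-methyl-3-(prop-1-en-2-yl)-4-[5-(trimethylsilyloxy)furan-3-yl]butanal | O=C[C@@](C)(C=C)[C@H](C(C)=C)[C@H](O[Si](C)(C)C(C)(C)C)c1coc(O[Si](C)(C)C)c1 | intermediate (not isolated)
19 | 6β-(tert-butyldimethylsilyloxy)-9α-(trimethylsilyloxy)-13-norelema-1,3,7(11)-trien-12,8α-olide | C=C[C@]1(C)[C@H](O[Si](C)(C)C)[C@@H]2OC(=O)C=C2[C@@H](O[Si](C)(C)C(C)(C)C)[C@H]1C(C)=C | intermediate (not isolated)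
20 | 6β-(tert-butyldimethylsilyloxy)-9α-hydroxy-13-norelema-1,3,7(11)-trien-12,8α-olide (product of the key step) | C=C[C@]1(C)[C@H](O)[C@@H]2OC(=O)C=C2[C@@H](O[Si](C)(C)C(C)(C)C)[C@H]1C(C)=C | intermediate
21 | 6β-(tert-butyldimethylsilyloxy)-9α-hydroxy-13-norelema-1,3-dien-12,8α-olide (7αH) | C=C[C@]1(C)[C@H](O)[C@@H]2OC(=O)C[C@H]2[C@@H](O[Si](C)(C)C(C)(C)C)[C@H]1C(C)=C | intermediate
22 | 6β-(tert-butyldimethylsilyloxy)-13-(dimethylamino)-9α-hydroxyelema-1,3-dien-12,8α-olide (C11 epimers) | C=C[C@]1(C)[C@H](O)[C@@H]2OC(=O)C(CN(C)C)[C@H]2[C@@H](O[Si](C)(C)C(C)(C)C)[C@H]1C(C)=C | intermediate (not isolated)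
23 | N-methyl ammonium iodide of 22 | C=C[C@]1(C)[C@H](O)[C@@H]2OC(=O)C(C[N+](C)(C)C)[C@H]2[C@@H](O[Si](C)(C)C(C)(C)C)[C@H]1C(C)=C.[I-] | intermediate (not isolated)
24 | 6β-(tert-butyldimethylsilyloxy)-9α-hydroxyelema-1,3,11(13)-trien-12,8α-olide | C=C[C@]1(C)[C@H](O)[C@@H]2OC(=O)C(=C)[C@H]2[C@@H](O[Si](C)(C)C(C)(C)C)[C@H]1C(C)=C | intermediate
25 | angelic acid | C/C=C(/C)C(=O)O | starting material
26 | angelic 2,4,6-trichlorobenzoic anhydride | C/C=C(/C)C(=O)OC(=O)c1c(Cl)cc(Cl)cc1Cl | intermediate (not isolated)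
27 | 9α-angeloyloxy-6β-(tert-butyldimethylsilyloxy)elema-1,3,11(13)-trien-12,8α-olide | C=C[C@]1(C)[C@H](OC(=O)/C(C)=C\C)[C@@H]2OC(=O)C(=C)[C@H]2[C@@H](O[Si](C)(C)C(C)(C)C)[C@H]1C(C)=C | intermediate
28 | 9α-angeloyloxy-6β-(tert-butyldimethylsilyloxy)-15-hydroxyelema-1,3,11(13)-trien-12,8α-olide | C=C[C@]1(C)[C@H](OC(=O)/C(C)=C\C)[C@@H]2OC(=O)C(=C)[C@H]2[C@@H](O[Si](C)(C)C(C)(C)C)[C@H]1C(=C)CO | intermediate (not isolated)
29 | 9α-angeloyloxy-6β-(tert-butyldimethylsilyloxy)-15-oxoelema-1,3,11(13)-trien-12,8α-olide | C=C[C@]1(C)[C@H](OC(=O)/C(C)=C\C)[C@@H]2OC(=O)C(=C)[C@H]2[C@@H](O[Si](C)(C)C(C)(C)C)[C@H]1C(=C)C=O | intermediate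
30 | 9α-angeloyloxy-6β-hydroxy-15-oxoelema-1,3,11(13)-trien-12,8α-olide (CNP0320538.1) | C=C[C@]1(C)[C@H](OC(=O)/C(C)=C\C)[C@@H]2OC(=O)C(=C)[C@H]2[C@@H](O)[C@H]1C(=C)C=O | target

Total step count: 18. Longest linear sequence: 18 steps (1 and 2 to 30).

Steps most likely to fail

Step 13. The closure may run through the competing chair, in which vinyl and isopropenyl are axial and the silyloxy group lies in the furan plane. That would bring C9 onto the other face of C8 and erode or invert the C8 configuration; ionisation of the C6 silyloxy group is a second loss channel. The fallback places a bromine on C11 so that allylic 1,3-strain forbids an in-plane silyloxy group and leaves only the intended chair. It sets out from aldehyde 10 and returns at 20. Aldehyde 10 is coupled (CrCl2, NiCl2, DMF) with commercial 3,4-dibromofuran-2(5H)-one (O=C1OCC(Br)=C1Br) at its more reactive C4 bromide to give the 3-bromobutenolide carbinols F1. Dess–Martin oxidation gives the bromo ketone F2 and Luche reduction the 6S bromo alcohol F3. TBSOTf with 2,6-lutidine gives the bis-silyl ether F4, HF·pyridine the primary alcohol F5, and Dess–Martin oxidation the bromo aldehyde F6. TMSOTf and Et3N then give the 3-bromo-2-silyloxyfuran F7, which closes to the 9-O-trimethylsilyl ether F8 and, after acidic work-up, the 11-bromo alcohol F9; vinylogous Mukaiyama aldol reactions of 3-bromo-2-silyloxyfurans are established. Hydrodebromination of F9 with Bu3SnH and Pd(PPh3)4 (zerovalent palladium) returns to 20.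

Step 14. Facial selectivity may be poor: hydride delivery from the β-face would give the cis-fused lactone. The fallback replaces substrate control by catalyst control. It sets out from 20 and returns at 21: the same copper hydride reduction is run with Cu(OAc)2·H2O and the enantiomer of DTBM-SEGPHOS matched to α-face delivery, so that the chiral ligand, as in enantioselective conjugate reductions of β-substituted butenolides, decides the face. No new compound is made.

Step 16. Acylation of the axial, neopentyl 9-hydroxyl may be incomplete, and forcing it risks Z-to-E drift of the angeloyl group. The fallback builds the Z-alkene on the ester instead of transferring it. It sets out from 24 and returns at 27: 24 is esterified (DCC, DMAP; the acid has no isomerisable alkene) with 2-[bis(2,2,2-trifluoroethoxy)phosphoryl]propanoic acid to give the phosphonopropionate F10. Still–Gennari olefination of F10 with acetaldehyde (KN(SiMe3)2, 18-crown-6, THF, −78 °C) then gives the Z-configured 2-methylbut-2-enoate, which is 27.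

Further compounds

F1 | step 13 | 3-bromo-4-[(2S,3S)-3-[(tert-butyldimethylsilyloxy)methyl]-1-hydroxy-3-methyl-2-(prop-1-en-2-yl)pent-4-en-1-yl]furan-2(5H)-one (C6 epimers) | CC(C)(C)[Si](C)(C)OC[C@@](C)(C=C)[C@H](C(C)=C)C(O)C1=C(Br)C(=O)OC1
F2 | step 13 | 3-bromo-4-[(2S,3S)-3-[(tert-butyldimethylsilyloxy)methyl]-3-methyl-2-(prop-1-en-2-yl)pent-4-enoyl]furan-2(5H)-one | CC(C)(C)[Si](C)(C)OC[C@@](C)(C=C)[C@H](C(C)=C)C(=O)C1=C(Br)C(=O)OC1
F3 | step 13 | 3-bromo analogue of 14 | CC(C)(C)[Si](C)(C)OC[C@@](C)(C=C)[C@H](C(C)=C)[C@H](O)C1=C(Br)C(=O)OC1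
F4 | step 13 | 3-bromo analogue of 15 | CC(C)(C)[Si](C)(C)OC[C@@](C)(C=C)[C@H](C(C)=C)[C@H](O[Si](C)(C)C(C)(C)C)C1=C(Br)C(=O)OC1
F5 | step 13 | 3-bromo analogue of 16 | OC[C@@](C)(C=C)[C@H](C(C)=C)[C@H](O[Si](C)(C)C(C)(C)C)C1=C(Br)C(=O)OC1
F6 | step 13 | 3-bromo analogue of 17 | O=C[C@@](C)(C=C)[C@H](C(C)=C)[C@H](O[Si](C)(C)C(C)(C)C)C1=C(Br)C(=O)OC1
F7 | step 13 | 3-bromo-2-(trimethylsilyloxy)furan analogue of 18 | O=C[C@@](C)(C=C)[C@H](C(C)=C)[C@H](O[Si](C)(C)C(C)(C)C)c1coc(O[Si](C)(C)C)c1Br
F8 | step 13 | 11-bromo analogue of 19 | C=C[C@]1(C)[C@H](O[Si](C)(C)C)[C@@H]2OC(=O)C(Br)=C2[C@@H](O[Si](C)(C)C(C)(C)C)[C@H]1C(C)=C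
F9 | step 13 | 11-bromo analogue of 20 | C=C[C@]1(C)[C@H](O)[C@@H]2OC(=O)C(Br)=C2[C@@H](O[Si](C)(C)C(C)(C)C)[C@H]1C(C)=C
F0 | step 14 | none | none
F10 | step 16 | 9α-{2-[bis(2,2,2-trifluoroethoxy)phosphoryl]propanoyloxy}-6β-(tert-butyldimethylsilyloxy)elema-1,3,11(13)-trien-12,8α-olide | C=C[C@]1(C)[C@H](OC(=O)C(C)P(=O)(OCC(F)(F)F)OCC(F)(F)F)[C@@H]2OC(=O)C(=C)[C@H]2[C@@H](O[Si](C)(C)C(C)(C)C)[C@H]1C(C)=C
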